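**Plan**

- The target, 5,7-dihydroxy-6-methoxy-3-(2,3,4-trimethoxyphenyl)-4H-chromen-4-one, is traced back to its 2,3-dihydro O5,O7-dibenzyl ether, and the pyranone ring of that isoflavanone is cut at three bonds: C4a–C4, C4–C3 and O1–C2.
- Enabling feature: the C4 carbonyl sits between ring-A carbon C4a and C3, and O1 is carried by C8a, ortho to C4a. An ortho-iodophenol (C8a–OH, C4a–I), carbon monoxide (C4) and a 1-arylvinyl boronate (C3 bearing ring B, C2 as the =CH2 terminus) therefore map onto ring C, with the phenol placed to close O1–C2.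
- Forward, ring-A piece: methyl 4-O-methylgallate → dibenzyl ether → benzaldehyde → Baeyer–Villiger phenol → mono-iodide. Ring-B piece: 2′,3′,4′-trimethoxyacetophenone → enol triflate → vinyl boronate.
- The two pieces and CO are joined in one pot and the phenoxide closes ring C, the only ring formed on the route. DDQ dehydrogenation and hydrogenolysis finish the synthesis.
- Stereochemistry: the target has no stereocentre. C3 of the isoflavanone is formed racemic and is erased by the C2–C3 dehydrogenation.

Key step: step 8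

Remark on the chemistry: the target is achiral, so the request for a single enantiomer is met by the constitution alone and no stereocontrol is needed.

**Route**

Step 1
Reactants: 1 methyl 3,5-dihydroxy-4-methoxybenzoate
Product: 2 methyl 3,5-bis(benzyloxy)-4-methoxybenzoate
Conditions: BnBr (2.3 equiv), K2CO3, DMF, 60 °C
Reagents that add atoms: benzyl bromide, BrCc1ccccc1
Why: Williamson etherification of the two equivalent phenols with a reactive benzylic halide under carbonate, which leaves the methyl ester untouched.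

Step 2
Reactants: 2 methyl 3,5-bis(benzyloxy)-4-methoxybenzoate
Product: 3 [3,5-bis(benzyloxy)-4-methoxyphenyl]methanol
Conditions: LiAlH4, THF, 0 °C to rt
Reagents that add atoms: none
Why: Hydride reduction of an aryl ester to the benzylic alcohol is routine, and aryl benzyl and methyl ethers are inert to LiAlH4.

Step 3
Reactants: 3 [3,5-bis(benzyloxy)-4-methoxyphenyl]methanol
Product: 4 3,5-bis(benzyloxy)-4-methoxybenzaldehyde
Conditions: activated MnO2 (excess), CH2Cl2, rt
Reagents that add atoms: none
Why: Activated MnO2 oxidises benzylic alcohols selectively to the aldehyde without over-oxidation and does not touch the ethers.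

Step 4
Reactants: 4 3,5-bis(benzyloxy)-4-methoxybenzaldehyde
Product: 6 3,5-bis(benzyloxy)-4-methoxyphenol, via aryl formate 5 (not isolated)
Conditions: mCPBA, CH2Cl2, 0 °C to rt; then K2CO3 (cat.), MeOH, rt
Reagents that add atoms: meta-chloroperoxybenzoic acid, O=C(OO)c1cccc(Cl)c1
Why: Baeyer–Villiger (Dakin-type) oxidation, in which the electron-rich para-alkoxyaryl group of the Criegee adduct migrates in preference to hydride to give the aryl formate, whose mild methanolysis should free the symmetric phenol.

Step 5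
Reactants: 6 3,5-bis(benzyloxy)-4-methoxyphenol
Product: 7 3,5-bis(benzyloxy)-2-iodo-4-methoxyphenol
Conditions: NIS (1.0 equiv), MeCN, −20 °C to 0 °C, dark
Reagents that add atoms: N-iodosuccinimide, O=C1CCC(=O)N1I
Why: Electrophilic aromatic iodination, in which the only two free ring positions are equivalent (each ortho to OH and ortho/para to the benzyloxy groups), so one equivalent of NIS can give only this regioisomer and the para position is blocked by OMe.

Step 6
Reactants: 8 2′,3′,4′-trimethoxyacetophenone
Product: 9 1-(2,3,4-trimethoxyphenyl)ethenyl trifluoromethanesulfonate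
Conditions: KHMDS, THF, −78 °C; then PhNTf2, −78 °C to 0 °C
Reagents that add atoms: N-phenylbis(trifluoromethanesulfonimide), O=S(=O)(N(c1ccccc1)S(=O)(=O)C(F)(F)F)C(F)(F)F
Why: Enol triflate formation by O-sulfonylation of the potassium enolate of a methyl ketone that has a single enolisable position, with the mild triflyl donor PhNTf2 avoiding elimination to the alkyne.

Step 7
Reactants: 9 1-(2,3,4-trimethoxyphenyl)ethenyl trifluoromethanesulfonate
Product: 10 4,4,5,5-tetramethyl-2-[1-(2,3,4-trimethoxyphenyl)ethenyl]-1,3,2-dioxaborolane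
Conditions: B2pin2, PdCl2(PPh3)2 (3 mol %), PPh3 (6 mol %), KOPh, toluene, 50 °C
Reagents that add atoms: bis(pinacolato)diboron, CC1(C)OB(OC1(C)C)B1OC(C)(C)C(C)(C)O1
Why: Miyaura borylation of an alkenyl triflate, in which the weak base KOPh promotes transmetalation of the diboron but not Suzuki coupling of the product with unreacted triflate.

Step 8
Reactants: 7 3,5-bis(benzyloxy)-2-iodo-4-methoxyphenol; 10 4,4,5,5-tetramethyl-2-[1-(2,3,4-trimethoxyphenyl)ethenyl]-1,3,2-dioxaborolane (1.5 equiv); 11 carbon monoxide
Product: 13 rac-5,7-bis(benzyloxy)-6-methoxy-3-(2,3,4-trimethoxyphenyl)chroman-4-one, via hydroxyaryl vinyl ketone 12 (not isolated)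
Conditions: PEPPSI-IPr (5 mol %), Cs2CO3 (3 equiv), CO (5 bar), PhCl, 80 °C
Reagents that add atoms: none
Why: Pd(0) adds oxidatively to the C–I bond of the phenoxide of 7, CO inserts to give the aroyl–palladium species, the alkenyl group of 10 is transmetalated under carbonate activation and reductive elimination forms C4a–C4 and C4–C3 in the hydroxyaryl vinyl ketone 12, whose phenoxide then adds to the methylene carbon to form O1–C2. The closest known reactions are the carbonylative Suzuki–Miyaura coupling of aryl iodides with alkenylboron reagents and the oxa-Michael closure of 2′-hydroxy-α-methylene-deoxybenzoins to isoflavanones. The pyranone ring closes in the 6-endo-trig mode, which is allowed and is driven by the strongly electrophilic α-aryl enone. C3 becomes a stereocentre by unselective protonation of the resulting enolate, so 13 is racemic by design with no controlling element, and the centre is removed in step 9. The selectivity needed is carbonylative over direct coupling and over intermolecular capture of the aroyl–palladium by phenoxide: the iodide is flanked by O-substituents on both sides, which slows transmetalation at the aryl–palladium stage so that CO insertion under 5 bar wins, the bulky NHC ligand speeds the final reductive elimination, and an intramolecular four-membered lactone cannot form. The excess of 10 covers any protodeboronation.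

Step 9
Reactants: 13 rac-5,7-bis(benzyloxy)-6-methoxy-3-(2,3,4-trimethoxyphenyl)chroman-4-one
Product: 14 5,7-bis(benzyloxy)-6-methoxy-3-(2,3,4-trimethoxyphenyl)-4H-chromen-4-one
Conditions: DDQ (1.5–2 equiv), 1,4-dioxane, reflux
Reagents that add atoms: none
Why: DDQ dehydrogenation of a chroman-4-one to the chromone, in which hydride loss from C2 (stabilised by O1) and proton loss from C3 give the conjugated 4-pyranone, while benzyl ethers without a para-donor are oxidised only slowly by DDQ.

Step 10
Reactants: 14 5,7-bis(benzyloxy)-6-methoxy-3-(2,3,4-trimethoxyphenyl)-4H-chromen-4-one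
Product: 15 5,7-dihydroxy-6-methoxy-3-(2,3,4-trimethoxyphenyl)-4H-chromen-4-one
Conditions: H2 (1 atm), 10% Pd/C, EtOAc/MeOH, rt, stopped after uptake of two equivalents
Reagents that add atoms: none
Why: Catalytic hydrogenolysis of aryl benzyl ethers, which is much faster than reduction of the vinylogous-ester C2=C3 bond of an isoflavone and leaves the four methyl ethers in place.

**Compound list**

1 | methyl 3,5-dihydroxy-4-methoxybenzoate | COC(=O)c1cc(O)c(OC)c(O)c1 | starting material
2 | methyl 3,5-bis(benzyloxy)-4-methoxybenzoate | COC(=O)c1cc(OCc2ccccc2)c(OC)c(OCc2ccccc2)c1 | intermediate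
3 | [3,5-bis(benzyloxy)-4-methoxyphenyl]methanol | OCc1cc(OCc2ccccc2)c(OC)c(OCc2ccccc2)c1 | intermediate
4 | 3,5-bis(benzyloxy)-4-methoxybenzaldehyde | O=Cc1cc(OCc2ccccc2)c(OC)c(OCc2ccccc2)c1 | intermediate
5 | 3,5-bis(benzyloxy)-4-methoxyphenyl formate | O=COc1cc(OCc2ccccc2)c(OC)c(OCc2ccccc2)c1 | intermediate
6 | 3,5-bis(benzyloxy)-4-methoxyphenol | Oc1cc(OCc2ccccc2)c(OC)c(OCc2ccccc2)c1 | intermediate
7 | 3,5-bis(benzyloxy)-2-iodo-4-methoxyphenol | Oc1cc(OCc2ccccc2)c(OC)c(OCc2ccccc2)c1I | intermediate
8 | 2′,3′,4′-trimethoxyacetophenone | CC(=O)c1ccc(OC)c(OC)c1OC | starting material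
9 | 1-(2,3,4-trimethoxyphenyl)ethenyl trifluoromethanesulfonate | C=C(OS(=O)(=O)C(F)(F)F)c1ccc(OC)c(OC)c1OC | intermediate
10 | 4,4,5,5-tetramethyl-2-[1-(2,3,4-trimethoxyphenyl)ethenyl]-1,3,2-dioxaborolane | COc1ccc(C(=C)B2OC(C)(C)C(C)(C)O2)c(OC)c1OC | intermediate
11 | carbon monoxide | [C-]#[O+] | starting material
12 | 1-[2,4-bis(benzyloxy)-6-hydroxy-3-methoxyphenyl]-2-(2,3,4-trimethoxyphenyl)prop-2-en-1-one | C=C(C(=O)c1c(O)cc(OCc2ccccc2)c(OC)c1OCc1ccccc1)c1ccc(OC)c(OC)c1OC | intermediate
13 | rac-5,7-bis(benzyloxy)-6-methoxy-3-(2,3,4-trimethoxyphenyl)chroman-4-one (racemic at C3) | COc1ccc(C2COc3cc(OCc4ccccc4)c(OC)c(OCc4ccccc4)c3C2=O)c(OC)c1OC | intermediate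
14 | 5,7-bis(benzyloxy)-6-methoxy-3-(2,3,4-trimethoxyphenyl)-4H-chromen-4-one | COc1ccc(-c2coc3cc(OCc4ccccc4)c(OC)c(OCc4ccccc4)c3c2=O)c(OC)c1OC | intermediate
15 | 5,7-dihydroxy-6-methoxy-3-(2,3,4-trimethoxyphenyl)-4H-chromen-4-one | COc1ccc(-c2coc3cc(O)c(OC)c(O)c3c2=O)c(OC)c1OC | target

**Step count**

Total: 10 steps. Longest linear sequence: 8 steps (1, 2, 3, 4, 5, 8, 9, 10); the boronate branch is steps 6 and 7.

**Steps most likely to fail**

Step 8. Direct, non-carbonylative coupling may outrun CO insertion, the α-arylvinyl boronate may protodeboronate, the aroyl–palladium species may be captured intermolecularly by phenoxide, or the vinyl ketone may polymerise before ring closure. The fallback builds the pyranone first and attaches ring B last. It sets out from 7: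
- Stille coupling with tributyl(1-ethoxyvinyl)stannane (Pd(PPh3)4, toluene, 100 °C) would give 3,5-bis(benzyloxy)-2-(1-ethoxyethenyl)-4-methoxyphenol F1.
- Hydrolysis during acidic work-up (1 M HCl, THF) would give 1-[2,4-bis(benzyloxy)-6-hydroxy-3-methoxyphenyl]ethan-1-one F2.
- Condensation with N,N-dimethylformamide dimethyl acetal (toluene, 90 °C) would give (E)-1-[2,4-bis(benzyloxy)-6-hydroxy-3-methoxyphenyl]-3-(dimethylamino)prop-2-en-1-one F3.
- Iodine in CHCl3/MeOH at rt would cyclise this to 5,7-bis(benzyloxy)-3-iodo-6-methoxy-4H-chromen-4-one F4.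
- Suzuki–Miyaura coupling with 2,3,4-trimethoxyphenylboronic acid (Pd(dppf)Cl2, Na2CO3, DME/H2O, 80 °C) would then give 14.

The route is rejoined at 14, so steps 8 and 9 are bypassed.

Step 6. The electron-rich α-aryl vinyl triflate may ionise and hydrolyse back to the ketone on work-up or chromatography, or eliminate to the aryl alkyne under base. The fallback avoids the triflate altogether. It sets out from 8:
- Condensation with 2,4,6-triisopropylbenzenesulfonohydrazide (MeOH, cat. HCl, rt) would give (E)-N′-[1-(2,3,4-trimethoxyphenyl)ethylidene]-2,4,6-triisopropylbenzenesulfonohydrazide F5.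
- A Shapiro reaction (n-BuLi, 2.2 equiv, THF/TMEDA, −78 °C to 0 °C) would generate [1-(2,3,4-trimethoxyphenyl)ethenyl]lithium F6.
- Quenching at −78 °C with 2-isopropoxy-4,4,5,5-tetramethyl-1,3,2-dioxaborolane would give 10.

The route is rejoined at 10, so 9 and step 7 are bypassed.

Step 9. Hydride abstraction by DDQ may stall, or may turn to the benzylic ether methylenes and the electron-rich ring B. The fallback replaces it by enolate selenenylation and oxidative elimination. It sets out from 13:
- Deprotonation with LiHMDS (THF, −78 °C) and trapping with PhSeCl would give rac-5,7-bis(benzyloxy)-6-methoxy-3-(phenylselanyl)-3-(2,3,4-trimethoxyphenyl)chroman-4-one F7.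
- Oxidation with 30% H2O2 (CH2Cl2/pyridine, 0 °C to rt) would give the selenoxide, 5,7-bis(benzyloxy)-6-methoxy-3-(phenylseleninyl)-3-(2,3,4-trimethoxyphenyl)chroman-4-one F8.
- This can only undergo syn-elimination toward the C2 hydrogens, giving 14.

The route is rejoined at 14.

**Further compounds**

F1 | step 8 | 3,5-bis(benzyloxy)-2-(1-ethoxyethenyl)-4-methoxyphenol | CCOC(=C)c1c(O)cc(OCc2ccccc2)c(OC)c1OCc1ccccc1
F2 | step 8 | 1-[2,4-bis(benzyloxy)-6-hydroxy-3-methoxyphenyl]ethan-1-one | CC(=O)c1c(O)cc(OCc2ccccc2)c(OC)c1OCc1ccccc1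
F3 | step 8 | (E)-1-[2,4-bis(benzyloxy)-6-hydroxy-3-methoxyphenyl]-3-(dimethylamino)prop-2-en-1-one | CN(C)/C=C/C(=O)c1c(O)cc(OCc2ccccc2)c(OC)c1OCc1ccccc1
F4 | step 8 | 5,7-bis(benzyloxy)-3-iodo-6-methoxy-4H-chromen-4-one | COc1c(OCc2ccccc2)cc2occ(I)c(=O)c2c1OCc1ccccc1
F5 | step 6 | (E)-N′-[1-(2,3,4-trimethoxyphenyl)ethylidene]-2,4,6-triisopropylbenzenesulfonohydrazide | C/C(=N\NS(=O)(=O)c1c(C(C)C)cc(C(C)C)cc1C(C)C)c1ccc(OC)c(OC)c1OC
F6 | step 6 | [1-(2,3,4-trimethoxyphenyl)ethenyl]lithium | [Li]C(=C)c1ccc(OC)c(OC)c1OC
F7 | step 9 | rac-5,7-bis(benzyloxy)-6-methoxy-3-(phenylselanyl)-3-(2,3,4-trimethoxyphenyl)chroman-4-one | COc1ccc(C2([Se]c3ccccc3)COc3cc(OCc4ccccc4)c(OC)c(OCc4ccccc4)c3C2=O)c(OC)c1OC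
F8 | step 9 | 5,7-bis(benzyloxy)-6-methoxy-3-(phenylseleninyl)-3-(2,3,4-trimethoxyphenyl)chroman-4-one (mixture of stereoisomers) | COc1ccc(C2([Se](=O)c3ccccc3)COc3cc(OCc4ccccc4)c(OC)c(OCc4ccccc4)c3C2=O)c(OC)c1OC
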